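**Retrosynthetic overview**

- Target 22 comes from triol 20 by acetate differentiation; the 8-carbinol of 20 (equatorial OH, axial CH3) comes from the 8(17)-methylene compound 18 by hydroxyl-directed epoxidation and hydride opening; 18 comes from the tricyclic keto lactone 16.
- Key disconnection: ring B of 16 is cut at C6–C7 and C9–C10 into enal 6 (ring A carrying C10=C5–C6HO and a C4 ester) and methyl ketone 11 (C7–C8(=O)–C9 with the finished diene side chain). Forward, this is a Michael addition, an aldol addition and a lactonisation in one flask.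
- Enabling feature: ring B holds a 1,3-dioxygenated C6(O)–C7–C8(O) unit (β-hydroxy ketone retron), with C9 α to C8 and the quaternary C10 β to C6. The equatorial C18 on C4 of ring A lies peri to O6, so a C4 ester can trap the aldol oxygen as a temporary γ-lactone.
- Order of rings: ring A is present from the start (1) and receives C4 by asymmetric conjugate methylation; ring B and the temporary lactone ring form together in step 8; the lactone is opened again in step 10.

Key step: step 8

Remark: labdane numbering (C1–C20) is used for all decalin compounds, and the CIP descriptors given define the configuration (ent-labdane series). ATPH, Al(OC6H3Ph2)3, is taken as a preformed reagent. The 6-alkoxide formed in step 8 is assumed to lactonise onto the neighbouring C4 methyl ester under the basic conditions.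

Step 1
Reactants: 1 methyl 3-oxocyclohex-1-ene-1-carboxylate
Product: 3 methyl (1S)-1-methyl-3-[(trimethylsilyl)oxy]cyclohex-2-ene-1-carboxylate, via zinc enolate 2 (not isolated)
Conditions: Me2Zn, Cu(OTf)2 (cat.), chiral sulfonate-NHC ligand (cat., from its imidazolinium salt; the enantiomer that gives the S centre), t-BuOMe, −30 °C; then Me3SiOTf, −30 → 0 °C
Reagents that add atoms: dimethylzinc C[Zn]C; trimethylsilyl trifluoromethanesulfonate C[Si](C)(C)OS(=O)(=O)C(F)(F)F
Why: Copper-catalysed asymmetric conjugate addition of a dialkylzinc to a β-ester-substituted cyclohexenone is an established route to an ester-bearing quaternary carbon, the chiral carbene–copper complex selecting the enone face (C4 set as S), and O-silylation of the zinc enolate fixes the enol ether towards C5.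

Step 2
Reactants: 3 methyl (1S)-1-methyl-3-[(trimethylsilyl)oxy]cyclohex-2-ene-1-carboxylate
Product: 4 methyl (1S)-2-(dimethoxymethyl)-1-methyl-3-oxocyclohexane-1-carboxylate
Conditions: HC(OMe)3, Me3SiOTf (cat.), CH2Cl2, −78 °C
Reagents that add atoms: trimethyl orthoformate COC(OC)OC
Why: Mukaiyama-type alkylation of the silyl enol ether by the dimethoxycarbenium ion puts the masked formyl carbon C6 on C5 only; the new stereocentre at C5 is lost again in step 4.

Step 3
Reactants: 4 methyl (1S)-2-(dimethoxymethyl)-1-methyl-3-oxocyclohexane-1-carboxylate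
Product: 5 methyl (1S)-2-(dimethoxymethyl)-3-hydroxy-1,3-dimethylcyclohexane-1-carboxylate
Conditions: MeMgBr, THF, −78 → 0 °C; aq NH4Cl
Reagents that add atoms: methylmagnesium bromide C[Mg]Br
Why: Grignard 1,2-addition to the ketone, which is far more reactive than the neopentyl ester, brings in C20; the configuration of the new carbinol carbon C10 is irrelevant because it becomes sp2 in step 4.

Step 4
Reactants: 5 methyl (1S)-2-(dimethoxymethyl)-3-hydroxy-1,3-dimethylcyclohexane-1-carboxylate
Product: 6 methyl (1S)-2-formyl-1,3-dimethylcyclohex-2-ene-1-carboxylate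
Conditions: TsOH·H2O (cat.), acetone/H2O, 40 °C
Reagents that add atoms: water O
Why: Acid hydrolysis of the acetal gives a β-hydroxy aldehyde that should lose water at once (acid-catalysed aldol dehydration via the tertiary cation) to the conjugated tetrasubstituted enal; C4 bears no acidic hydrogen and keeps its configuration.

Step 5
Reactants: 7 isoprene; 8 2-(2-bromoethyl)-2-methyl-1,3-dioxolane
Product: 10 2-methyl-2-(4-methylidenehex-5-en-1-yl)-1,3-dioxolane, via isoprenylpotassium 9 (not isolated)
Conditions: 7, KN(i-Pr)2 (from LiN(i-Pr)2 and KOt-Bu), THF, −78 °C; then 8, −78 → −20 °C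
Reagents that add atoms: none
Why: Allylic metalation of isoprene at its methyl group gives a cross-conjugated allylpotassium that is alkylated at CH2 by the primary bromide (SN2), a known entry to 2-substituted buta-1,3-dienes; no stereocentre is formed.

Step 6
Reactants: 10 2-methyl-2-(4-methylidenehex-5-en-1-yl)-1,3-dioxolane
Product: 11 6-methylideneoct-7-en-2-one
Conditions: PPTS (cat.), THF/H2O, 50 °C
Reagents that add atoms: water O
Why: Mild acid-catalysed ketal hydrolysis frees the methyl ketone without harming the 1,3-diene; no stereocentre.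

Step 7
Reactants: 11 6-methylideneoct-7-en-2-one
Product: 12 trimethyl{[(2Z)-6-methylideneocta-2,7-dien-2-yl]oxy}silane
Conditions: Me3SiCl, NaI, Et3N, MeCN, rt
Reagents that add atoms: chlorotrimethylsilane C[Si](C)(C)Cl
Why: Silylation under equilibrating conditions (iodotrimethylsilane and amine) should give mainly the more substituted internal (Z)-silyl enol ether, which fixes the site of enolate formation at C9; the minor terminal isomer is removed by distillation.

Step 8
Reactants: 6 methyl (1S)-2-formyl-1,3-dimethylcyclohex-2-ene-1-carboxylate; 12 trimethyl{[(2Z)-6-methylideneocta-2,7-dien-2-yl]oxy}silane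
Product: 16 keto lactone (4S,5S,6R,9S,10R)-8-oxo-17-norlabda-13(16),14-dien-18,6-olide, via lithium enolate 13 (not isolated), via keto aldehyde 14 (not isolated), via ketol ester 15 (not isolated)
Conditions: 12, MeLi, Et2O, 0 °C; added to 6 and Al(OC6H3Ph2)3 (ATPH, 1.1 equiv), toluene, −78 °C; then MeOH, NaOMe (cat.), −78 → 0 °C; aq NH4Cl
Reagents that add atoms: none
Why: Proposed new method: the bowl of ATPH wraps the formyl oxygen of 6 and leaves only the β-carbon C10 open, so the preformed internal lithium (Z)-enolate 13 should add 1,4 through C9 (Michael addition) to give the aluminium enolate of 14; methanol returns the aldehyde, methoxide closes ring B by 6-(enolendo)-exo-trig aldol addition of C7 to C6, and the new 6-alkoxide acylates itself on the neighbouring C4 ester (5-exo-trig lactonisation, which blocks retro-aldol). The closest known reaction types are the ATPH-directed 1,4-addition of lithium enolates and alkyllithiums to enals and the base-mediated Michael–aldol annulation of methyl ketones with β,β-disubstituted enones (isophorone type); neither has been shown for a fully substituted enal β-carbon. C10 is set under kinetic control: the enolate attacks axially on the face of the pseudo-axial C4 ester, which is the smaller 1,3-neighbour and can hold the lithium ion, and so anti to the C4 methyl. C5, C6 and C9 are epimerisable under the methoxide conditions and should settle as the trans-fused ketol with equatorial 6-oxygen (an axial one would be 1,3-diaxial to two methyl groups) and equatorial side chain, and the peri lactone then locks C5 and C6. The selectivities needed are 1,4 over 1,2 (ATPH shield), C9 over C7 as the first nucleophile (regiodefined enolate at −78 °C) and the C10 face (C4 ester).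

Step 9
Reactants: 16 keto lactone (4S,5S,6R,9S,10R)-8-oxo-17-norlabda-13(16),14-dien-18,6-olide
Product: 17 (4S,5S,6R,9R,10S)-labda-8(17),13(16),14-trien-18,6-olide
Conditions: Zn, CH2Br2, TiCl4, THF/CH2Cl2, 0 °C → rt
Reagents that add atoms: dibromomethane BrCBr
Why: Lombardo methylenation is non-basic and attacks ketones but not lactones, so the hindered enolisable β-acyloxy ketone should give the exocyclic alkene without β-elimination or epimerisation at C9; no new stereocentre (descriptors at C9 and C10 change by priority only).

Step 10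
Reactants: 17 (4S,5S,6R,9R,10S)-labda-8(17),13(16),14-trien-18,6-olide
Product: 18 (4S,5S,6R,9R,10S)-labda-8(17),13(16),14-triene-6,18-diol
Conditions: LiAlH4, THF, 0 °C → rt
Reagents that add atoms: none
Why: Hydride reduction of the γ-lactone releases the equatorial 6-hydroxyl (needed to direct step 11) and the 18-carbinol; alkenes and stereocentres are untouched.

Step 11
Reactants: 18 (4S,5S,6R,9R,10S)-labda-8(17),13(16),14-triene-6,18-diol
Product: 19 (4S,5S,6R,8S,9S,10R)-8,17-epoxylabda-13(16),14-diene-6,18-diol
Conditions: VO(acac)2 (cat.), t-BuOOH, CH2Cl2, 0 °C → rt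
Reagents that add atoms: tert-butyl hydroperoxide CC(C)(C)OO
Why: In this hydroxyl-directed vanadium-catalysed epoxidation the vanadate ester of the homoallylic equatorial 6-OH should deliver oxygen only to the C8=C17 methylene and from its own side, which is also the side away from the axial C20 methyl, so the C8–O bond becomes equatorial (8S) and the diene is left alone.

Step 12
Reactants: 19 (4S,5S,6R,8S,9S,10R)-8,17-epoxylabda-13(16),14-diene-6,18-diol
Product: 20 (4S,5S,6R,8S,9S,10R)-labda-13(16),14-diene-6,8,18-triol
Conditions: LiAlH4, THF, 0 °C → reflux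
Reagents that add atoms: none
Why: Hydride opens the spiro epoxide by SN2 attack at its unsubstituted CH2, which becomes the axial C17 methyl, while the C8–O bond and its configuration are kept (tertiary equatorial alcohol).

Step 13
Reactants: 20 (4S,5S,6R,8S,9S,10R)-labda-13(16),14-diene-6,8,18-triol
Product: 21 (4S,5S,6R,8S,9S,10R)-8-hydroxylabda-13(16),14-diene-6,18-diyl diacetate
Conditions: Ac2O, pyridine, DMAP (cat.), CH2Cl2, 0 °C → rt
Reagents that add atoms: acetic anhydride CC(=O)OC(C)=O
Why: DMAP-catalysed acylation esterifies the primary and the secondary hydroxyl, whereas the tertiary 8-OH, flanked by an axial methyl and C9, should stay free under these conditions.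

Step 14
Reactants: 21 (4S,5S,6R,8S,9S,10R)-8-hydroxylabda-13(16),14-diene-6,18-diyl diacetate
Product: 22 (4S,5S,6R,8S,9S,10R)-8,18-dihydroxylabda-13(16),14-dien-6-yl acetate
Conditions: K2CO3 (cat.), MeOH, 0 °C
Reagents that add atoms: none
Why: Base-catalysed transesterification with methanol should cleave the unhindered primary 18-acetate much faster than the secondary 6-acetate, which is shielded by C4 and C5, so that stopping at the monoacetate gives the target.

**Compound list**

1 | methyl 3-oxocyclohex-1-ene-1-carboxylate | COC(=O)C1=CC(=O)CCC1 | starting material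
2 | methylzinc enolate of methyl (1S)-1-methyl-3-oxocyclohexane-1-carboxylate | COC(=O)[C@@]1(C)CCCC(O[Zn]C)=C1 | intermediate
3 | methyl (1S)-1-methyl-3-[(trimethylsilyl)oxy]cyclohex-2-ene-1-carboxylate | COC(=O)[C@@]1(C)CCCC(O[Si](C)(C)C)=C1 | intermediate
4 | methyl (1S)-2-(dimethoxymethyl)-1-methyl-3-oxocyclohexane-1-carboxylate (C2 epimers) | COC(=O)[C@@]1(C)CCCC(=O)C1C(OC)OC | intermediate
5 | methyl (1S)-2-(dimethoxymethyl)-3-hydroxy-1,3-dimethylcyclohexane-1-carboxylate (C2 and C3 epimers) | COC(=O)[C@@]1(C)CCCC(C)(O)C1C(OC)OC | intermediate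
6 | methyl (1S)-2-formyl-1,3-dimethylcyclohex-2-ene-1-carboxylate | COC(=O)[C@@]1(C)CCCC(C)=C1C=O | intermediate
7 | isoprene (2-methylbuta-1,3-diene) | C=CC(C)=C | starting material
8 | 2-(2-bromoethyl)-2-methyl-1,3-dioxolane | CC1(CCBr)OCCO1 | starting material
9 | (2-methylidenebut-3-en-1-yl)potassium | C=CC(=C)C[K] | intermediate
10 | 2-methyl-2-(4-methylidenehex-5-en-1-yl)-1,3-dioxolane | CC1(CCCC(=C)C=C)OCCO1 | intermediate
11 | 6-methylideneoct-7-en-2-one | CC(=O)CCCC(=C)C=C | intermediate
12 | trimethyl{[(2Z)-6-methylideneocta-2,7-dien-2-yl]oxy}silane | C/C(O[Si](C)(C)C)=C/CCC(=C)C=C | intermediate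
13 | lithium (2Z)-6-methylideneocta-2,7-dien-2-olate | C/C(O[Li])=C/CCC(=C)C=C | intermediate
14 | methyl (1S,3R)-2-formyl-1,3-dimethyl-3-(6-methylidene-2-oxooct-7-en-3-yl)cyclohexane-1-carboxylate (ring C2 and side-chain C3 not fixed) | C=CC(=C)CCC(C(C)=O)[C@]1(C)CCC[C@](C)(C(=O)OC)C1C=O | intermediate
15 | methyl (4S,5S,6R,9S,10R)-6-hydroxy-8-oxo-17-norlabda-13(16),14-dien-18-oate | C=CC(=C)CC[C@H]1[C@]2(C)CCC[C@](C)(C(=O)OC)[C@H]2[C@H](O)CC1=O | intermediate
16 | (4S,5S,6R,9S,10R)-8-oxo-17-norlabda-13(16),14-dien-18,6-olide | C=CC(=C)CC[C@H]1[C@]2(C)CCC[C@](C)(C(=O)O3)[C@H]2[C@H]3CC1=O | intermediate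
17 | (4S,5S,6R,9R,10S)-labda-8(17),13(16),14-trien-18,6-olide | C=CC(=C)CC[C@H]1[C@]2(C)CCC[C@](C)(C(=O)O3)[C@H]2[C@H]3CC1=C | intermediate
18 | (4S,5S,6R,9R,10S)-labda-8(17),13(16),14-triene-6,18-diol | C=CC(=C)CC[C@H]1[C@]2(C)CCC[C@](C)(CO)[C@H]2[C@H](O)CC1=C | intermediate
19 | (4S,5S,6R,8S,9S,10R)-8,17-epoxylabda-13(16),14-diene-6,18-diol | C=CC(=C)CC[C@H]1[C@]2(C)CCC[C@](C)(CO)[C@H]2[C@H](O)C[C@]1(C3)O3 | intermediate
20 | (4S,5S,6R,8S,9S,10R)-labda-13(16),14-diene-6,8,18-triol | C=CC(=C)CC[C@H]1[C@]2(C)CCC[C@](C)(CO)[C@H]2[C@H](O)C[C@]1(C)O | intermediate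
21 | (4S,5S,6R,8S,9S,10R)-8-hydroxylabda-13(16),14-diene-6,18-diyl diacetate | C=CC(=C)CC[C@H]1[C@]2(C)CCC[C@](C)(COC(C)=O)[C@H]2[C@H](OC(C)=O)C[C@]1(C)O | intermediate
22 | (4S,5S,6R,8S,9S,10R)-8,18-dihydroxylabda-13(16),14-dien-6-yl acetate | C=CC(=C)CC[C@H]1[C@]2(C)CCC[C@](C)(CO)[C@H]2[C@H](OC(C)=O)C[C@]1(C)O | target

**Step count**

Total step count: 14. Longest linear sequence: 11 steps (steps 1–4 and 8–14).

**Steps most likely to fail**

Step 8 (proposed method). What may go wrong: proton transfer from the γ-positions of the ATPH-bound enal to the enolate (enolate scrambling instead of C–C bond formation), too slow attack at the fully substituted β-carbon, or insufficient facial discrimination at C10. The fallback uses known pericyclic chemistry instead of an anionic addition and sets out from 6 and 12. An inverse-electron-demand hetero-Diels–Alder reaction of enal 6 (as 1-oxadiene) with silyl enol ether 12, under Yb(fod)3 catalysis or high pressure, should give the cycloadduct methyl (4aS,8S)-3,4a,8-trimethyl-4-(3-methylidenepent-4-en-1-yl)-3-[(trimethylsilyl)oxy]-4,4a,5,6,7,8-hexahydro-3H-isochromene-8-carboxylate F1, which already holds the C9–C10 bond. Dilute HCl in THF opens its silyl ketal to keto aldehyde 14, and NaOMe in MeOH then closes ring B by aldol addition through 15 and lactonises to 16, where the route is rejoined.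

Step 4. What may go wrong: retro-aldol cleavage of the C5–C10 bond in the intermediate β-hydroxy aldehyde (ring opening) competing with dehydration. The fallback is the classical alkoxymethylidene-ketone transposition and sets out from 3. MeLi releases lithium (3S)-3-(methoxycarbonyl)-3-methylcyclohex-1-en-1-olate F2, which is formylated with ethyl formate to methyl (1S)-2-(hydroxymethylidene)-1-methyl-3-oxocyclohexane-1-carboxylate F3. O-Alkylation with 2-bromopropane and K2CO3 in DMF gives methyl (1S)-1-methyl-3-oxo-2-[(propan-2-yloxy)methylidene]cyclohexane-1-carboxylate F4. MeMgBr adds to the ketone to give methyl (1S)-3-hydroxy-1,3-dimethyl-2-[(propan-2-yloxy)methylidene]cyclohexane-1-carboxylate F5. Dilute aqueous HCl ionises this tertiary allylic alcohol to an alkoxy-stabilised allyl cation, which is hydrolysed with allylic transposition to enal 6 without passing through a β-hydroxy aldehyde; the route is rejoined at 6.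

Step 14. What may go wrong: over-methanolysis of the 6-acetate or acetyl migration from O6 to O18. The fallback protects first and sets out from triol 20. tert-Butyldimethylsilyl chloride and imidazole silylate only the primary hydroxyl to give (4S,5S,6R,8S,9S,10R)-18-{[tert-butyl(dimethyl)silyl]oxy}labda-13(16),14-diene-6,8-diol F6. Ac2O with DMAP acetylates the 6-hydroxyl to give (4S,5S,6R,8S,9S,10R)-18-{[tert-butyl(dimethyl)silyl]oxy}-8-hydroxylabda-13(16),14-dien-6-yl acetate F7. HF·pyridine removes the silyl ether and gives target 22.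

Further compounds
F1 | step 8 | methyl (4aS,8S)-3,4a,8-trimethyl-4-(3-methylidenepent-4-en-1-yl)-3-[(trimethylsilyl)oxy]-4,4a,5,6,7,8-hexahydro-3H-isochromene-8-carboxylate | C=CC(=C)CCC1C(C)(O[Si](C)(C)C)OC=C2[C@@](C)(C(=O)OC)CCC[C@]21C
F2 | step 4 | lithium (3S)-3-(methoxycarbonyl)-3-methylcyclohex-1-en-1-olate | COC(=O)[C@@]1(C)CCCC(O[Li])=C1
F3 | step 4 | methyl (1S)-2-(hydroxymethylidene)-1-methyl-3-oxocyclohexane-1-carboxylate | COC(=O)[C@@]1(C)CCCC(=O)C1=CO
F4 | step 4 | methyl (1S)-1-methyl-3-oxo-2-[(propan-2-yloxy)methylidene]cyclohexane-1-carboxylate | COC(=O)[C@@]1(C)CCCC(=O)C1=COC(C)C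
F5 | step 4 | methyl (1S)-3-hydroxy-1,3-dimethyl-2-[(propan-2-yloxy)methylidene]cyclohexane-1-carboxylate | COC(=O)[C@@]1(C)CCCC(C)(O)C1=COC(C)C
F6 | step 14 | (4S,5S,6R,8S,9S,10R)-18-{[tert-butyl(dimethyl)silyl]oxy}labda-13(16),14-diene-6,8-diol | C=CC(=C)CC[C@H]1[C@]2(C)CCC[C@](C)(CO[Si](C)(C)C(C)(C)C)[C@H]2[C@H](O)C[C@]1(C)O
F7 | step 14 | (4S,5S,6R,8S,9S,10R)-18-{[tert-butyl(dimethyl)silyl]oxy}-8-hydroxylabda-13(16),14-dien-6-yl acetate | C=CC(=C)CC[C@H]1[C@]2(C)CCC[C@](C)(CO[Si](C)(C)C(C)(C)C)[C@H]2[C@H](OC(C)=O)C[C@]1(C)O
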